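**Retrosynthetic overview**

1. Prostanoid numbering is used (C1 ester carbon, ring C8–C12, C20 chain end). Late stage: C12–OAc by acetylation; C7=C8 by aldol addition/dehydration of the C8 enolate of a 4-silyloxycyclopent-2-enone with the (4R,5Z)-enal C1–C7 (C4 from asymmetric transfer hydrogenation of an ynone); C14=C15 by Z-selective Wittig reaction of a C14 aldehyde.
2. Key disconnection: the only ring is cut at C8–C9 and C11–C12 into a methyl ketone (C8H3–C12=O, carrying C13–C15) and a β-(phenylthio)acryloylsilane (C9–C10–C11). Both bonds and the quaternary carbinol C12 are made in one Brook-rearrangement-mediated [3+2] annulation.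
3. Enabling feature: in ring C8–C9–C10–C11–C12 the carbonyl carbon C9 is joined through C10=C11 to the oxygenated carbon C12, and C12 is joined back to C9 through the methylene C8. C9 can therefore be an acyl carbon bearing silicon (its shift to O9 makes C11 nucleophilic), and C12/C8 a ketone and its α-carbon. Silicon on C9 and sulfur on C11 are temporary activators, lost as silanol and sulfenic acid when the enone is unmasked.
4. Stereocontrol: C12 is set in the key step under the influence of a dioxolane stereocentre at C14 (ester from the (S)-malic acid series). This temporary ring also masks the C14 aldehyde and is cleaved by periodate.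
5. Ring order: one ring only, formed in step 5. Steps 1–4, 9–10 and 12–17 make the four building blocks; steps 6–8, 11 and 18–21 elaborate the ring.

Key step: step 5

Assumption (face selectivity in step 5): the carbanion is taken to close on the lithium-chelated ketone anti to the dioxolane CH2 (1,3-anti), which turns (14S) into (12R) in 13; if the preference proved to be the opposite, the same route would be run from the (4R)-enantiomer of 1.

Assumption (C11): compounds 13–16 are drawn with sulfur trans to the C12 oxygen, the course expected from the E-acylsilane; the cis epimer would behave identically because C11 becomes sp2 in step 8.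

**Route**

Step 1
Reactants: 1 methyl 2-[(4S)-2,2-dimethyl-1,3-dioxolan-4-yl]acetate
Product: 2 2-[(4S)-2,2-dimethyl-1,3-dioxolan-4-yl]-N-methoxy-N-methylacetamide
Conditions: MeNH(OMe)·HCl, iPrMgCl, THF, −20 → 0 °C
Reagents that add atoms: N,O-dimethylhydroxylamine hydrochloride, CNOC.Cl
Why: Weinreb amide formation by acyl substitution of the ester with the chloromagnesium amide made in the flask, which at this temperature is faster than β-elimination of the dioxolane oxygen and leaves the C14 stereocentre untouched.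

Step 2
Reactants: 2 2-[(4S)-2,2-dimethyl-1,3-dioxolan-4-yl]-N-methoxy-N-methylacetamide
Product: 3 1-[(4S)-2,2-dimethyl-1,3-dioxolan-4-yl]propan-2-one
Conditions: MeMgBr, THF, 0 °C; aq. NH4Cl
Reagents that add atoms: methylmagnesium bromide, C[Mg]Br
Why: Grignard addition to a Weinreb amide stops at the ketone because the magnesium-chelated tetrahedral adduct collapses only on work-up.

Step 3
Reactants: 4 methoxyallene
Product: 6 tert-butyl(1-methoxypropa-1,2-dien-1-yl)dimethylsilane, via 1-lithio-1-methoxyallene 5 (not isolated)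
Conditions: n-BuLi, THF, −78 °C; TBSCl, −78 °C → rt
Reagents that add atoms: tert-butyldimethylsilyl chloride, CC(C)(C)[Si](C)(C)Cl
Why: α-lithiation of the allenyl ether next to oxygen followed by C-silylation is the standard entry to 1-alkoxy-1-silylallenes, which are masked acryloylsilanes.

Step 4
Reactants: 6 tert-butyl(1-methoxypropa-1,2-dien-1-yl)dimethylsilane
Product: 9 (E)-1-[tert-butyl(dimethyl)silyl]-3-(phenylsulfanyl)prop-2-en-1-one, via 3-lithio allene 7 (not isolated), via 3-(phenylsulfanyl) allene 8 (not isolated)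
Conditions: n-BuLi, THF, −78 °C; PhSSPh, −78 → 0 °C; then 1 M aq. HCl, THF, rt
Reagents that add atoms: diphenyl disulfide, c1ccc(SSc2ccccc2)cc1; water, O
Why: the remaining allenic terminus is lithiated and sulfenylated, and acid hydrolysis of the allenyl ether (protonation at the central carbon, then loss of methanol) unmasks the acylsilane as the thermodynamically preferred E vinylogous thioester.

Step 5
Reactants: 3 1-[(4S)-2,2-dimethyl-1,3-dioxolan-4-yl]propan-2-one; 9 (E)-1-[tert-butyl(dimethyl)silyl]-3-(phenylsulfanyl)prop-2-en-1-one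
Product: 13 (1R,2R)-4-{[tert-butyl(dimethyl)silyl]oxy}-1-{[(4S)-2,2-dimethyl-1,3-dioxolan-4-yl]methyl}-2-(phenylsulfanyl)cyclopent-3-en-1-ol, via lithium enolate 10 (not isolated), via silyl alkoxide adduct 11 (not isolated), via siloxyallyl-lithium 12 (not isolated)
Conditions: LiN(iPr)2 (1.05 equiv), THF, −80 °C; then 9, −80 → −30 °C; aq. NH4Cl
Reagents that add atoms: none
Why: The kinetic methyl enolate 10 adds to the aldehyde-like acylsilane carbonyl of 9 (bond C8–C9), the α-silyl alkoxide 11 undergoes a 1,2-Brook shift of silicon from C9 to oxygen to give the sulfur-stabilised siloxyallyl anion 12, and its γ-carbon C11 closes on the ketone carbon C12 (bond C11–C12) to give the cyclopentenolate. The closest known reaction type is the Brook-rearrangement-mediated [3+2] annulation of β-(phenylthio)acryloylsilanes with lithium enolates of alkyl methyl ketones. The single ring (C8–C9–C10–C11–C12) closes 5-exo-trig with respect to the C12=O bond, a closure that may equally run through 3-exo-trig attack of C9 on C12 and oxyanion-accelerated 1,3-shift of the resulting vinylcyclopropanolate to the same product. The new stereocentre C12 is controlled by the dioxolane stereocentre C14 of 3: in the six-membered lithium chelate between the ketone oxygen and the dioxolane oxygen, C11 should enter trans to C15 (1,3-anti), which is 12R in 13 and becomes 12S in the target, while C11 (drawn trans to the hydroxyl) is erased in step 8. The step needs methyl-side enolisation (secured by the amide base at −80 °C and the β-branched CH2 side), 1,2- instead of 1,4-addition (secured by the sulfur donor at C11 and the electrophilic Si–C=O group) and face selectivity at C12, where the minor epimer is a diastereomer because of C14 and is removed by chromatography at this stage.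

Step 6
Reactants: 13 (1R,2R)-4-{[tert-butyl(dimethyl)silyl]oxy}-1-{[(4S)-2,2-dimethyl-1,3-dioxolan-4-yl]methyl}-2-(phenylsulfanyl)cyclopent-3-en-1-ol
Product: 14 (4S)-4-{[(1R,2R)-1,4-bis{[tert-butyl(dimethyl)silyl]oxy}-2-(phenylsulfanyl)cyclopent-3-en-1-yl]methyl}-2,2-dimethyl-1,3-dioxolane
Conditions: TBSOTf, 2,6-lutidine, CH2Cl2, −78 → 0 °C
Reagents that add atoms: tert-butyldimethylsilyl trifluoromethanesulfonate, CC(C)(C)[Si](C)(C)OS(=O)(=O)C(F)(F)F
Why: silyl triflate silylation of the hindered tertiary carbinol gives an ether that is a poor leaving group in the later C8 enolate and, unlike the enol silyl ether, survives aqueous acid.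

Step 7
Reactants: 14 (4S)-4-{[(1R,2R)-1,4-bis{[tert-butyl(dimethyl)silyl]oxy}-2-(phenylsulfanyl)cyclopent-3-en-1-yl]methyl}-2,2-dimethyl-1,3-dioxolane
Product: 15 (3R,4R)-3-{[tert-butyl(dimethyl)silyl]oxy}-3-[(2S)-2,3-dihydroxypropyl]-4-(phenylsulfanyl)cyclopentan-1-one
Conditions: 1 M aq. HCl, THF, 0 °C → rt
Reagents that add atoms: none
Why: acid hydrolysis cleaves the enol silyl ether (C-protonation) and the terminal acetonide while the tertiary alkyl silyl ether is too hindered to react, so the C9 ketone and the C14/C15 glycol are unmasked in one operation.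

Step 8
Reactants: 15 (3R,4R)-3-{[tert-butyl(dimethyl)silyl]oxy}-3-[(2S)-2,3-dihydroxypropyl]-4-(phenylsulfanyl)cyclopentan-1-one
Product: 17 2-[(1R)-1-{[tert-butyl(dimethyl)silyl]oxy}-4-oxocyclopent-2-en-1-yl]acetaldehyde, via sulfoxide aldehyde 16 (not isolated)
Conditions: NaIO4 (2.5 equiv), THF/H2O, 0 °C → rt; then toluene, CaCO3 (acid scavenger), 80 °C
Reagents that add atoms: sodium periodate, [Na+].[O-]I(=O)(=O)=O (oxygen of the sulfoxide in 16, lost again in the elimination)
Why: periodate glycol cleavage removes the auxiliary stereocentre C14 as the aldehyde and oxidises the sulfide to the sulfoxide, whose thermal syn-elimination can only use a C10 hydrogen and therefore gives the C10=C11 enone.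

Step 9
Reactants: 18 (Z)-hex-3-en-1-ol
Product: 19 (Z)-1-iodohex-3-ene
Conditions: I2, PPh3, imidazole, CH2Cl2, 0 °C → rt
Reagents that add atoms: iodine, II
Why: Appel-type iodination of the primary alcohol by SN2 displacement of the oxyphosphonium ion leaves the Z alkene untouched.

Step 10
Reactants: 19 (Z)-1-iodohex-3-ene
Product: 20 [(Z)-hex-3-en-1-yl]triphenylphosphonium iodide
Conditions: PPh3, MeCN, reflux
Reagents that add atoms: triphenylphosphine, c1ccc(P(c2ccccc2)c2ccccc2)cc1
Why: SN2 quaternisation of the phosphine by the primary iodide.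

Step 11
Reactants: 20 [(Z)-hex-3-en-1-yl]triphenylphosphonium iodide; 17 2-[(1R)-1-{[tert-butyl(dimethyl)silyl]oxy}-4-oxocyclopent-2-en-1-yl]acetaldehyde
Product: 22 (4R)-4-{[tert-butyl(dimethyl)silyl]oxy}-4-[(2Z,5Z)-octa-2,5-dien-1-yl]cyclopent-2-en-1-one, via phosphorus ylide 21 (not isolated)
Conditions: NaN(SiMe3)2, THF, −78 °C; then 17, −78 → −20 °C
Reagents that add atoms: none
Why: Wittig olefination with a non-stabilised ylide under lithium-free conditions gives the Z alkene C14=C15 through the kinetic cis-oxaphosphetane, and the aldehyde reacts much faster than the enone at low temperature.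

Step 12
Reactants: 23 methyl 4-chloro-4-oxobutanoate; 24 tert-butyl(dimethyl)(prop-2-yn-1-yloxy)silane
Product: 25 methyl 7-{[tert-butyl(dimethyl)silyl]oxy}-4-oxohept-5-ynoate
Conditions: PdCl2(PPh3)2 (2 mol %), CuI (4 mol %), Et3N, THF, rt
Reagents that add atoms: none
Why: acyl Sonogashira coupling of the acid chloride with the terminal alkyne gives the ynone without touching the methyl ester.

Step 13
Reactants: 25 methyl 7-{[tert-butyl(dimethyl)silyl]oxy}-4-oxohept-5-ynoate
Product: 26 methyl (4R)-7-{[tert-butyl(dimethyl)silyl]oxy}-4-hydroxyhept-5-ynoate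
Conditions: Ru(p-cymene)[(R,R)-TsNCH(Ph)CH(Ph)NH] (1 mol %), iPrOH, rt
Reagents that add atoms: none
Why: Noyori-type asymmetric transfer hydrogenation of an alkynyl ketone, in which the alkynyl group takes the role of the aryl group of aryl ketones so that the (R,R)-catalyst should deliver hydride to give the 4R carbinol, under neutral conditions that do not lactonise the γ-hydroxy ester.

Step 14
Reactants: 26 methyl (4R)-7-{[tert-butyl(dimethyl)silyl]oxy}-4-hydroxyhept-5-ynoate
Product: 27 methyl (4R)-4-acetoxy-7-{[tert-butyl(dimethyl)silyl]oxy}hept-5-ynoate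
Conditions: Ac2O, pyridine, DMAP (cat.), CH2Cl2, 0 °C
Reagents that add atoms: acetic anhydride, CC(=O)OC(C)=O
Why: DMAP-catalysed acetylation installs the C4 acetate of the target at once and blocks γ-lactonisation.

Step 15
Reactants: 27 methyl (4R)-4-acetoxy-7-{[tert-butyl(dimethyl)silyl]oxy}hept-5-ynoate
Product: 28 methyl (4R,5Z)-4-acetoxy-7-{[tert-butyl(dimethyl)silyl]oxy}hept-5-enoate
Conditions: H2 (1 atm), Pd/CaCO3 poisoned with Pb(OAc)2 (Lindlar catalyst), quinoline, EtOAc, rt
Reagents that add atoms: none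
Why: Lindlar semihydrogenation adds hydrogen syn to the alkyne and so fixes the 5Z geometry.

Step 16
Reactants: 28 methyl (4R,5Z)-4-acetoxy-7-{[tert-butyl(dimethyl)silyl]oxy}hept-5-enoate
Product: 29 methyl (4R,5Z)-4-acetoxy-7-hydroxyhept-5-enoate
Conditions: HF·pyridine, pyridine, THF, 0 °C
Reagents that add atoms: none
Why: buffered fluoride desilylation of the primary silyl ether under slightly acidic conditions avoids acetyl migration from O4 to O7.

Step 17
Reactants: 29 methyl (4R,5Z)-4-acetoxy-7-hydroxyhept-5-enoate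
Product: 30 methyl (4R,5Z)-4-acetoxy-7-oxohept-5-enoate
Conditions: Dess–Martin periodinane, pyridine, CH2Cl2, 0 °C; used at once
Reagents that add atoms: none
Why: Dess–Martin oxidation of the allylic alcohol under buffered, non-enolising conditions should give the Z enal without isomerisation to the E enal.

Step 18
Reactants: 22 (4R)-4-{[tert-butyl(dimethyl)silyl]oxy}-4-[(2Z,5Z)-octa-2,5-dien-1-yl]cyclopent-2-en-1-one; 30 methyl (4R,5Z)-4-acetoxy-7-oxohept-5-enoate
Product: 32 methyl (4R,5Z,7S)-4-acetoxy-7-[(1R,5S)-5-{[tert-butyl(dimethyl)silyl]oxy}-5-[(2Z,5Z)-octa-2,5-dien-1-yl]-2-oxocyclopent-3-en-1-yl]-7-hydroxyhept-5-enoate (anti aldol isomer drawn; C7/C8 isomers converge in step 19), via lithium dienolate 31 (not isolated)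
Conditions: LiN(iPr)2, THF, −78 °C; then 30, −78 °C; aq. NH4Cl at −78 °C
Reagents that add atoms: none
Why: the kinetic cross-conjugated enolate can form only at C8 and adds 1,2 to the enal in an aldol addition at −78 °C, where neither loss of the silyloxy group nor attack on the ester or acetate should compete, and the new C7 and C8 centres (a mixture is expected) are both erased in step 19.

Step 19
Reactants: 32 methyl (4R,5Z,7S)-4-acetoxy-7-[(1R,5S)-5-{[tert-butyl(dimethyl)silyl]oxy}-5-[(2Z,5Z)-octa-2,5-dien-1-yl]-2-oxocyclopent-3-en-1-yl]-7-hydroxyhept-5-enoate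
Product: 34 methyl (4R,5Z,7E)-4-acetoxy-7-[(5S)-5-{[tert-butyl(dimethyl)silyl]oxy}-5-[(2Z,5Z)-octa-2,5-dien-1-yl]-2-oxocyclopent-3-en-1-ylidene]hept-5-enoate, via mesylate 33 (not isolated)
Conditions: MsCl, Et3N, CH2Cl2, −20 °C; then DBU, 0 °C
Reagents that add atoms: methanesulfonyl chloride, CS(=O)(=O)Cl (mesyl group of 33, lost again in the elimination)
Why: mesylation and E1cB elimination through the C8 enolate converts all aldol diastereomers into the cross-conjugated dienone, and the 7E isomer with C6 anti to the C9 carbonyl is expected to predominate as in other 2-alkylidenecyclopentanones, a 7Z by-product being separable by chromatography.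

Step 20
Reactants: 34 methyl (4R,5Z,7E)-4-acetoxy-7-[(5S)-5-{[tert-butyl(dimethyl)silyl]oxy}-5-[(2Z,5Z)-octa-2,5-dien-1-yl]-2-oxocyclopent-3-en-1-ylidene]hept-5-enoate
Product: 35 methyl (4R,5Z,7E)-4-acetoxy-7-[(5S)-5-hydroxy-5-[(2Z,5Z)-octa-2,5-dien-1-yl]-2-oxocyclopent-3-en-1-ylidene]hept-5-enoate
Conditions: HF·pyridine (excess), THF, 0 °C → rt
Reagents that add atoms: none
Why: fluoride desilylation under acidic, non-basic conditions spares the esters and the dienone, and ionisation of the doubly allylic C12–O bond is not a concern because it would give a cyclopentadienyl-type cation.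

Step 21
Reactants: 35 methyl (4R,5Z,7E)-4-acetoxy-7-[(5S)-5-hydroxy-5-[(2Z,5Z)-octa-2,5-dien-1-yl]-2-oxocyclopent-3-en-1-ylidene]hept-5-enoate
Product: 36 methyl (4R,5Z,7E)-4-acetoxy-7-[(5S)-5-acetoxy-5-[(2Z,5Z)-octa-2,5-dien-1-yl]-2-oxocyclopent-3-en-1-ylidene]hept-5-enoate
Conditions: Ac2O, DMAP, Et3N, CH2Cl2, rt
Reagents that add atoms: acetic anhydride, CC(=O)OC(C)=O
Why: DMAP-catalysed acetylation of the tertiary C12 alcohol through the acylpyridinium ion completes the target without touching any stereocentre.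

**Compound list**

1 | methyl 2-[(4S)-2,2-dimethyl-1,3-dioxolan-4-yl]acetate | COC(=O)C[C@H]1COC(C)(C)O1 | starting material
2 | 2-[(4S)-2,2-dimethyl-1,3-dioxolan-4-yl]-N-methoxy-N-methylacetamide | CON(C)C(=O)C[C@H]1COC(C)(C)O1 | intermediate
3 | 1-[(4S)-2,2-dimethyl-1,3-dioxolan-4-yl]propan-2-one | CC(=O)C[C@H]1COC(C)(C)O1 | intermediate
4 | methoxyallene (1-methoxypropa-1,2-diene) | COC=C=C | starting material
5 | 1-lithio-1-methoxyallene | COC([Li])=C=C | intermediate
6 | tert-butyl(1-methoxypropa-1,2-dien-1-yl)dimethylsilane | COC(=C=C)[Si](C)(C)C(C)(C)C | intermediate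
7 | 3-lithio derivative of 6 (lithium on the allene terminus) | COC(=C=C[Li])[Si](C)(C)C(C)(C)C | intermediate
8 | tert-butyl[1-methoxy-3-(phenylsulfanyl)propa-1,2-dien-1-yl]dimethylsilane (racemic allene) | COC(=C=CSc1ccccc1)[Si](C)(C)C(C)(C)C | intermediate
9 | (E)-1-[tert-butyl(dimethyl)silyl]-3-(phenylsulfanyl)prop-2-en-1-one | CC(C)(C)[Si](C)(C)C(=O)/C=C/Sc1ccccc1 | intermediate
10 | lithium 3-[(4S)-2,2-dimethyl-1,3-dioxolan-4-yl]prop-1-en-2-olate (methyl-side enolate of 3) | C=C(O[Li])C[C@H]1COC(C)(C)O1 | intermediate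
11 | lithium (1E)-3-[tert-butyl(dimethyl)silyl]-6-[(4S)-2,2-dimethyl-1,3-dioxolan-4-yl]-5-oxo-1-(phenylsulfanyl)hex-1-en-3-olate (both epimers at the carbinol carbon) | CC(C)(C)[Si](C)(C)C(O[Li])(/C=C/Sc1ccccc1)CC(=O)C[C@H]1COC(C)(C)O1 | intermediate
12 | siloxyallyl-lithium from the Brook shift: (2E)-3-{[tert-butyl(dimethyl)silyl]oxy}-6-[(4S)-2,2-dimethyl-1,3-dioxolan-4-yl]-5-oxo-1-(phenylsulfanyl)hex-2-en-1-yl-lithium (delocalised, C11 not configurationally fixed) | CC(C)(C)[Si](C)(C)O/C(CC(=O)C[C@H]1COC(C)(C)O1)=C/C([Li])Sc1ccccc1 | intermediate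
13 | (1R,2R)-4-{[tert-butyl(dimethyl)silyl]oxy}-1-{[(4S)-2,2-dimethyl-1,3-dioxolan-4-yl]methyl}-2-(phenylsulfanyl)cyclopent-3-en-1-ol | CC1(C)OC[C@H](C[C@]2(O)[C@H](Sc3ccccc3)C=C(O[Si](C)(C)C(C)(C)C)C2)O1 | intermediate
14 | (4S)-4-{[(1R,2R)-1,4-bis{[tert-butyl(dimethyl)silyl]oxy}-2-(phenylsulfanyl)cyclopent-3-en-1-yl]methyl}-2,2-dimethyl-1,3-dioxolane | CC1(C)OC[C@H](C[C@]2(O[Si](C)(C)C(C)(C)C)[C@H](Sc3ccccc3)C=C(O[Si](C)(C)C(C)(C)C)C2)O1 | intermediate
15 | (3R,4R)-3-{[tert-butyl(dimethyl)silyl]oxy}-3-[(2S)-2,3-dihydroxypropyl]-4-(phenylsulfanyl)cyclopentan-1-one | OC[C@@H](O)C[C@]1(O[Si](C)(C)C(C)(C)C)[C@H](Sc2ccccc2)CC(=O)C1 | intermediate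
16 | 2-[(1R,2R)-1-{[tert-butyl(dimethyl)silyl]oxy}-4-oxo-2-(phenylsulfinyl)cyclopentyl]acetaldehyde (both epimers at sulfur) | O=CC[C@]1(O[Si](C)(C)C(C)(C)C)[C@H](S(=O)c2ccccc2)CC(=O)C1 | intermediate
17 | 2-[(1R)-1-{[tert-butyl(dimethyl)silyl]oxy}-4-oxocyclopent-2-en-1-yl]acetaldehyde | O=CC[C@]1(O[Si](C)(C)C(C)(C)C)C=CC(=O)C1 | intermediate
18 | (Z)-hex-3-en-1-ol | CC/C=C\CCO | starting material
19 | (Z)-1-iodohex-3-ene | CC/C=C\CCI | intermediate
20 | [(Z)-hex-3-en-1-yl]triphenylphosphonium iodide | CC/C=C\CC[P+](c1ccccc1)(c1ccccc1)c1ccccc1.[I-] | intermediate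
21 | [(Z)-hex-3-en-1-ylidene]triphenylphosphorane | CC/C=C\CC=P(c1ccccc1)(c1ccccc1)c1ccccc1 | intermediate
22 | (4R)-4-{[tert-butyl(dimethyl)silyl]oxy}-4-[(2Z,5Z)-octa-2,5-dien-1-yl]cyclopent-2-en-1-one | CC/C=C\C/C=C\C[C@]1(O[Si](C)(C)C(C)(C)C)C=CC(=O)C1 | intermediate
23 | methyl 4-chloro-4-oxobutanoate | COC(=O)CCC(Cl)=O | starting material
24 | tert-butyl(dimethyl)(prop-2-yn-1-yloxy)silane | C#CCO[Si](C)(C)C(C)(C)C | starting material
25 | methyl 7-{[tert-butyl(dimethyl)silyl]oxy}-4-oxohept-5-ynoate | COC(=O)CCC(=O)C#CCO[Si](C)(C)C(C)(C)C | intermediate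
26 | methyl (4R)-7-{[tert-butyl(dimethyl)silyl]oxy}-4-hydroxyhept-5-ynoate | COC(=O)CC[C@@H](O)C#CCO[Si](C)(C)C(C)(C)C | intermediate
27 | methyl (4R)-4-acetoxy-7-{[tert-butyl(dimethyl)silyl]oxy}hept-5-ynoate | COC(=O)CC[C@@H](OC(C)=O)C#CCO[Si](C)(C)C(C)(C)C | intermediate
28 | methyl (4R,5Z)-4-acetoxy-7-{[tert-butyl(dimethyl)silyl]oxy}hept-5-enoate | COC(=O)CC[C@@H](OC(C)=O)/C=C\CO[Si](C)(C)C(C)(C)C | intermediate
29 | methyl (4R,5Z)-4-acetoxy-7-hydroxyhept-5-enoate | COC(=O)CC[C@@H](OC(C)=O)/C=C\CO | intermediate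
30 | methyl (4R,5Z)-4-acetoxy-7-oxohept-5-enoate | COC(=O)CC[C@@H](OC(C)=O)/C=C\C=O | intermediate
31 | lithium C8 dienolate of 22 (C12 unchanged) | CC/C=C\C/C=C\C[C@]1(O[Si](C)(C)C(C)(C)C)C=CC(O[Li])=C1 | intermediate
32 | methyl (4R,5Z,7S)-4-acetoxy-7-[(1R,5S)-5-{[tert-butyl(dimethyl)silyl]oxy}-5-[(2Z,5Z)-octa-2,5-dien-1-yl]-2-oxocyclopent-3-en-1-yl]-7-hydroxyhept-5-enoate (anti aldol isomer drawn; mixture at C7 and C8 expected) | CC/C=C\C/C=C\C[C@]1(O[Si](C)(C)C(C)(C)C)C=CC(=O)[C@@H]1[C@@H](O)/C=C\[C@@H](CCC(=O)OC)OC(C)=O | intermediate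
33 | C7 methanesulfonate of 32 | CC/C=C\C/C=C\C[C@]1(O[Si](C)(C)C(C)(C)C)C=CC(=O)[C@@H]1[C@@H](OS(C)(=O)=O)/C=C\[C@@H](CCC(=O)OC)OC(C)=O | intermediate
34 | methyl (4R,5Z,7E)-4-acetoxy-7-[(5S)-5-{[tert-butyl(dimethyl)silyl]oxy}-5-[(2Z,5Z)-octa-2,5-dien-1-yl]-2-oxocyclopent-3-en-1-ylidene]hept-5-enoate | CC/C=C\C/C=C\C[C@]1(O[Si](C)(C)C(C)(C)C)C=CC(=O)/C1=C/C=C\[C@@H](CCC(=O)OC)OC(C)=O | intermediate
35 | methyl (4R,5Z,7E)-4-acetoxy-7-[(5S)-5-hydroxy-5-[(2Z,5Z)-octa-2,5-dien-1-yl]-2-oxocyclopent-3-en-1-ylidene]hept-5-enoate | CC/C=C\C/C=C\C[C@]1(O)C=CC(=O)/C1=C/C=C\[C@@H](CCC(=O)OC)OC(C)=O | intermediate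
36 | methyl (4R,5Z,7E)-4-acetoxy-7-[(5S)-5-acetoxy-5-[(2Z,5Z)-octa-2,5-dien-1-yl]-2-oxocyclopent-3-en-1-ylidene]hept-5-enoate (17,18-dehydro-clavulone I) | CC/C=C\C/C=C\C[C@]1(OC(C)=O)C=CC(=O)/C1=C/C=C\[C@@H](CCC(=O)OC)OC(C)=O | target

**Step count**

Total step count: 21.
Longest linear sequence: 11 steps (1, 2, 5, 6, 7, 8, 11, 18, 19, 20, 21).

**Steps most likely to fail**

Step 5. What may go wrong: weak or reversed face selection at C12, because the controlling centre C14 is three bonds away, and proton transfer from the ketone to the siloxyallyl anion before ring closure. Fallback (resolution instead of substrate control): it sets out from acylsilane 9, which is annulated under the same conditions with the lithium enolate of commercial 4,4-dimethoxybutan-2-one to give the racemic cyclopentenol F1. TBSOTf and 2,6-lutidine at −78 °C give the racemic bis-silyl ether F2. 1 M aq. HCl in THF hydrolyses the enol silyl ether and the dimethyl acetal to the racemic keto aldehyde F3. NaIO4 oxidises the sulfide to the racemic sulfoxide F4, which eliminates in toluene at 80 °C to the racemic enone aldehyde F5. Preparative chromatography on a chiral stationary phase then brings the route back at 17. Steps 1, 2 and 7 are no longer needed.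

Step 19. What may go wrong: loss of geometric control in the E1cB elimination, giving the 7Z alkylidene, and base-induced drift of C5=C6 from Z to E. Fallback (olefination in place of aldol addition and dehydration, replacing steps 18 and 19): it sets out from enone 22. LiN(iPr)2 followed by ClP(O)(OEt)2 gives the dienyl phosphate F6. A second treatment with LiN(iPr)2 brings about the 1,3-shift of phosphorus from oxygen to C8 and gives the β-keto phosphonate F7 (C8 epimers). Horner–Wadsworth–Emmons reaction of F7 with enal 30 under LiCl and iPr2NEt in MeCN should give the 7E dienone directly and comes back to the route at 34.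

Step 11. What may go wrong: the basic ylide enolises the β-silyloxy aldehyde or the enone (loss of silanolate, aldol side reactions) or adds to the enone. Fallback (Wittig reaction before the enone exists): it sets out from diol 15. NaIO4 (1 equiv, 0 °C, short contact) cleaves only the glycol and gives the keto aldehyde F8. Ylide 21 converts F8 into the (Z,Z)-dienyl ketone F9. NaIO4 at rt then gives the sulfoxide F10, whose thermal elimination in toluene at 80 °C comes back to the route at 22.

**Further compounds**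

F1 | step 5 | racemic 4-{[tert-butyl(dimethyl)silyl]oxy}-1-(2,2-dimethoxyethyl)-2-(phenylsulfanyl)cyclopent-3-en-1-ol (sulfur trans to the C12 oxygen) | COC(OC)C[C@]1(O)[C@H](Sc2ccccc2)C=C(O[Si](C)(C)C(C)(C)C)C1.COC(OC)C[C@@]1(O)[C@@H](Sc2ccccc2)C=C(O[Si](C)(C)C(C)(C)C)C1
F2 | step 5 | racemic 1,4-bis{[tert-butyl(dimethyl)silyl]oxy}-1-(2,2-dimethoxyethyl)-2-(phenylsulfanyl)cyclopent-3-ene (sulfur trans to the C12 oxygen) | COC(OC)C[C@]1(O[Si](C)(C)C(C)(C)C)[C@H](Sc2ccccc2)C=C(O[Si](C)(C)C(C)(C)C)C1.COC(OC)C[C@@]1(O[Si](C)(C)C(C)(C)C)[C@@H](Sc2ccccc2)C=C(O[Si](C)(C)C(C)(C)C)C1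
F3 | step 5 | racemic 2-[(1R*,2R*)-1-{[tert-butyl(dimethyl)silyl]oxy}-4-oxo-2-(phenylsulfanyl)cyclopentyl]acetaldehyde | O=CC[C@]1(O[Si](C)(C)C(C)(C)C)[C@H](Sc2ccccc2)CC(=O)C1.O=CC[C@@]1(O[Si](C)(C)C(C)(C)C)[C@@H](Sc2ccccc2)CC(=O)C1
F4 | step 5 | racemic 2-[(1R*,2R*)-1-{[tert-butyl(dimethyl)silyl]oxy}-4-oxo-2-(phenylsulfinyl)cyclopentyl]acetaldehyde (both epimers at sulfur) | O=CC[C@]1(O[Si](C)(C)C(C)(C)C)[C@H](S(=O)c2ccccc2)CC(=O)C1.O=CC[C@@]1(O[Si](C)(C)C(C)(C)C)[C@@H](S(=O)c2ccccc2)CC(=O)C1
F5 | step 5 | racemic 2-(1-{[tert-butyl(dimethyl)silyl]oxy}-4-oxocyclopent-2-en-1-yl)acetaldehyde | O=CC[C@]1(O[Si](C)(C)C(C)(C)C)C=CC(=O)C1.O=CC[C@@]1(O[Si](C)(C)C(C)(C)C)C=CC(=O)C1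
F6 | step 19 | diethyl 3-{[tert-butyl(dimethyl)silyl]oxy}-3-[(2Z,5Z)-octa-2,5-dien-1-yl]cyclopenta-1,4-dien-1-yl phosphate (C12 configured as in 22) | CC/C=C\C/C=C\C[C@]1(O[Si](C)(C)C(C)(C)C)C=CC(OP(=O)(OCC)OCC)=C1
F7 | step 19 | diethyl {5-{[tert-butyl(dimethyl)silyl]oxy}-5-[(2Z,5Z)-octa-2,5-dien-1-yl]-2-oxocyclopent-3-en-1-yl}phosphonate (C12 configured as in 22; both C8 epimers) | CC/C=C\C/C=C\C[C@]1(O[Si](C)(C)C(C)(C)C)C=CC(=O)C1P(=O)(OCC)OCC
F8 | step 11 | 2-[(1R,2R)-1-{[tert-butyl(dimethyl)silyl]oxy}-4-oxo-2-(phenylsulfanyl)cyclopentyl]acetaldehyde | O=CC[C@]1(O[Si](C)(C)C(C)(C)C)[C@H](Sc2ccccc2)CC(=O)C1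
F9 | step 11 | (3R,4R)-3-{[tert-butyl(dimethyl)silyl]oxy}-3-[(2Z,5Z)-octa-2,5-dien-1-yl]-4-(phenylsulfanyl)cyclopentan-1-one | CC/C=C\C/C=C\C[C@]1(O[Si](C)(C)C(C)(C)C)[C@H](Sc2ccccc2)CC(=O)C1
F10 | step 11 | (3R,4R)-3-{[tert-butyl(dimethyl)silyl]oxy}-3-[(2Z,5Z)-octa-2,5-dien-1-yl]-4-(phenylsulfinyl)cyclopentan-1-one (both epimers at sulfur) | CC/C=C\C/C=C\C[C@]1(O[Si](C)(C)C(C)(C)C)[C@H](S(=O)c2ccccc2)CC(=O)C1
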